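**Retrosynthetic overview**
1. Target 19 ⇒ triol 18: the C2–O1 bond is made last, by acid-mediated closure of the tetrahydrofuran; 18 comes from hydride opening of aldol lactone 17.
2. 17 ⇒ (S)-β-(3,4-dimethoxybenzyl)-γ-butyrolactone 8 + 3,4,5-trimethoxybenzaldehyde 14 (C2–C3 bond, trans-selective aldol).
3. 8 ⇒ prochiral 3-(3,4-dimethoxybenzyl)oxetane 6 + CO: enantioselective carbonylative ring expansion of the four-membered ether to the five-membered lactone, which sets C4.
4. 6 ⇒ 3-methyleneoxetane 4 + 4-bromoveratrole 3 (from catechol 1); 14 ⇐ p-cresol 9 (bromination/hydrolysis, methoxylation, methylation).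
5. Ring order: oxetane (purchased) → γ-lactone (step 4) → opened and re-closed as the tetrahydrofuran (step 8).

Assumption: the carbinol carbon created in step 7 is carried as both epimers (drawn without a wedge in 16, 17 and 18) because step 8 erases it, and within a one-pot step only intermediates that mark a change of reagent or stage are numbered.

**Route**

Step 1
Reactants: 1 catechol
Product: 2 1,2-dimethoxybenzene (veratrole)
Conditions: MeI (2.5 equiv), K2CO3 (2.5 equiv), acetone, reflux
Reagents that add atoms: iodomethane (CI)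
Why: double Williamson O-methylation (phenoxide SN2 on iodomethane); no stereocentre is involved.

Step 2
Reactants: 2 1,2-dimethoxybenzene
Product: 3 4-bromo-1,2-dimethoxybenzene
Conditions: NBS (1.02 equiv), MeCN, 0 °C → rt
Reagents that add atoms: N-bromosuccinimide (O=C1CCC(=O)N1Br)
Why: electrophilic aromatic bromination; the position para to one methoxy group is the only unhindered activated site, so monobromination at C4 is clean.

Step 3
Reactants: 4 3-methyleneoxetane; 3 4-bromo-1,2-dimethoxybenzene
Product: 6 3-(3,4-dimethoxybenzyl)oxetane, via B-(oxetan-3-ylmethyl)-9-BBN 5 (not isolated)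
Conditions: 9-BBN (1.1 equiv), THF, 0 °C → rt; then 3, PdCl2(dppf) (3 mol %), 3 M aq. NaOH, THF, 65 °C
Reagents that add atoms: none
Why: anti-Markovnikov hydroboration puts boron on the exocyclic CH2 and the B-alkyl Suzuki–Miyaura coupling transfers this primary alkyl group to the aryl bromide; the oxetane tolerates base and the product is achiral with a prochiral C3.

Step 4
Reactants: 6 3-(3,4-dimethoxybenzyl)oxetane; 7 carbon monoxide
Product: 8 (S)-4-(3,4-dimethoxybenzyl)dihydrofuran-2(3H)-one
Conditions: [(salcy)Cr(THF)2][Co(CO)4] (5 mol %, as the single enantiomer required for 8; salcy = dianion of N,N'-bis(3,5-di-tert-butylsalicylidene)-trans-cyclohexane-1,2-diamine), CO (60 bar), 1,2-dimethoxyethane, 60 °C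
Reagents that add atoms: none
Why: Proposed new method: enantioselective desymmetrising carbonylative ring expansion of a prochiral 3-substituted oxetane — the chiral salen-chromium cation binds the oxetane oxygen, [Co(CO)4]− opens one of the two enantiotopic O–CH2 bonds by backside SN2 attack (the enantio-determining event; C3 itself is never touched), CO inserts into the Co–alkyl bond and the chromium-bound alkoxide closes on the acyl cobalt to release the γ-lactone and the ion pair, so the choice of CH2 fixes C4 of 8 as S or R (the sense must be found by experiment, and the catalyst enantiomer that gives the S lactone is the one used); the closest known reactions are the achiral [Lewis acid][Co(CO)4]-catalysed carbonylation of oxetanes to γ-butyrolactones, the enantioselective carbonylation of meso-epoxides with chiral salen-chromium cobaltates and chiral-acid-catalysed desymmetrising openings of 3-substituted oxetanes.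

Step 5
Reactants: 9 p-cresol
Product: 12 3,5-dibromo-4-hydroxybenzaldehyde, via 2,6-dibromo-4-methylphenol 10 (not isolated), via 2,6-dibromo-4-(dibromomethyl)phenol 11 (not isolated)
Conditions: Br2 (2.05 equiv), o-dichlorobenzene, 30 °C; Br2 (2.05 equiv), 150 °C; then H2O, 100 °C
Reagents that add atoms: bromine (BrBr); water (O)
Why: electrophilic bromination fills both positions ortho to the hydroxyl, further bromine at 150 °C brominates the para-hydroxybenzylic methyl group twice and hydrolysis of the benzal bromide gives the aldehyde (the established one-pot industrial sequence); no stereocentre.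

Step 6
Reactants: 12 3,5-dibromo-4-hydroxybenzaldehyde
Product: 14 3,4,5-trimethoxybenzaldehyde, via sodium 4-formyl-2,6-dimethoxyphenolate 13 (not isolated)
Conditions: NaOMe (3.3 equiv), CuCl (5 mol %), DMF/MeOH, 115 °C; then Me2SO4 (1.5 equiv), 60 °C
Reagents that add atoms: sodium methoxide (C[O-].[Na+]); dimethyl sulfate (COS(=O)(=O)OC)
Why: Ullmann-type copper-catalysed substitution of both aryl bromides by methoxide on the phenoxide (the syringaldehyde process), then SN2 O-methylation of the phenoxide by dimethyl sulfate; no stereocentre.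

Step 7
Reactants: 8 (S)-4-(3,4-dimethoxybenzyl)dihydrofuran-2(3H)-one; 14 3,4,5-trimethoxybenzaldehyde
Product: 17 (3R,4S)-4-(3,4-dimethoxybenzyl)-3-[hydroxy(3,4,5-trimethoxyphenyl)methyl]dihydrofuran-2(3H)-one (both carbinol epimers), via lithium lactone enolate 15 (not isolated), via lithium aldolate 16 (not isolated)
Conditions: LiN(i-Pr)2 (1.1 equiv), THF, −78 °C; then 14 (1.1 equiv), −78 °C; AcOH quench at −78 °C
Reagents that add atoms: none
Why: aldol addition of the lithium enolate to the non-enolisable aldehyde; the aldehyde adds to the enolate face anti to the C4 benzyl group, setting C3 as R (3,4-trans), while the carbinol centre forms unselectively and is erased in step 8.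

Step 8
Reactants: 17 (3R,4S)-4-(3,4-dimethoxybenzyl)-3-[hydroxy(3,4,5-trimethoxyphenyl)methyl]dihydrofuran-2(3H)-one
Product: 19 [(2R,3S,4S)-4-(3,4-dimethoxybenzyl)-2-(3,4,5-trimethoxyphenyl)tetrahydrofuran-3-yl]methanol, via triol 18 (not isolated)
Conditions: LiAlH4 (2.5 equiv), THF, 0 °C → rt; aqueous work-up; then camphorsulfonic acid (0.2 equiv), CH2Cl2, 0 °C → rt, Et3N quench at full conversion
Reagents that add atoms: none
Why: LiAlH4 reduces the lactone to the 1,4-diol without touching C3 or C4, and the acid then ionises the benzylic alcohol (either epimer) to the trimethoxybenzylic cation, which is captured in a five-membered closure by the primary hydroxyl on the benzyl-bearing branch (the other primary hydroxyl could only give an oxetane) with the aryl group trans to the neighbouring CH2OH, setting C2 as R — the dehydrative SN1 cycloetherification used for lariciresinol-type lignans.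

**Compound list**
1 | catechol (benzene-1,2-diol) | Oc1ccccc1O | starting material
2 | 1,2-dimethoxybenzene (veratrole) | COc1ccccc1OC | intermediate
3 | 4-bromo-1,2-dimethoxybenzene | COc1ccc(Br)cc1OC | intermediate
4 | 3-methyleneoxetane | C=C1COC1 | starting material
5 | 9-(oxetan-3-ylmethyl)-9-borabicyclo[3.3.1]nonane | C1OCC1CB1C2CCCC1CCC2 | intermediate
6 | 3-(3,4-dimethoxybenzyl)oxetane | COc1ccc(CC2COC2)cc1OC | intermediate
7 | carbon monoxide | [C-]#[O+] | starting material
8 | (S)-4-(3,4-dimethoxybenzyl)dihydrofuran-2(3H)-one | COc1ccc(C[C@@H]2COC(=O)C2)cc1OC | intermediate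
9 | p-cresol (4-methylphenol) | Cc1ccc(O)cc1 | starting material
10 | 2,6-dibromo-4-methylphenol | Cc1cc(Br)c(O)c(Br)c1 | intermediate
11 | 2,6-dibromo-4-(dibromomethyl)phenol | Oc1c(Br)cc(C(Br)Br)cc1Br | intermediate
12 | 3,5-dibromo-4-hydroxybenzaldehyde | O=Cc1cc(Br)c(O)c(Br)c1 | intermediate
13 | sodium 4-formyl-2,6-dimethoxyphenolate | [Na+].[O-]c1c(OC)cc(C=O)cc1OC | intermediate
14 | 3,4,5-trimethoxybenzaldehyde | COc1cc(C=O)cc(OC)c1OC | intermediate
15 | lithium (S)-4-(3,4-dimethoxybenzyl)-4,5-dihydrofuran-2-olate (lithium enolate of 8) | [Li+].COc1ccc(C[C@@H]2COC([O-])=C2)cc1OC | intermediate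
16 | lithium [(3R,4S)-4-(3,4-dimethoxybenzyl)-2-oxotetrahydrofuran-3-yl](3,4,5-trimethoxyphenyl)methanolate (both carbinol epimers) | [Li+].COc1ccc(C[C@@H]2COC(=O)[C@H]2C([O-])c2cc(OC)c(OC)c(OC)c2)cc1OC | intermediate
17 | (3R,4S)-4-(3,4-dimethoxybenzyl)-3-[hydroxy(3,4,5-trimethoxyphenyl)methyl]dihydrofuran-2(3H)-one (both carbinol epimers; 3,4-trans) | COc1ccc(C[C@@H]2COC(=O)[C@H]2C(O)c2cc(OC)c(OC)c(OC)c2)cc1OC | intermediate
18 | (2S,3S)-2-(3,4-dimethoxybenzyl)-3-[hydroxy(3,4,5-trimethoxyphenyl)methyl]butane-1,4-diol (both carbinol epimers) | COc1ccc(C[C@H](CO)[C@@H](CO)C(O)c2cc(OC)c(OC)c(OC)c2)cc1OC | intermediate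
19 | [(2R,3S,4S)-4-(3,4-dimethoxybenzyl)-2-(3,4,5-trimethoxyphenyl)tetrahydrofuran-3-yl]methanol (aryl and CH2OH trans, CH2OH and benzyl cis) | COc1ccc(C[C@@H]2CO[C@@H](c3cc(OC)c(OC)c(OC)c3)[C@@H]2CO)cc1OC | target

**Step count and risk**

Total steps: 8. Longest linear sequence: 6 (steps 1, 2, 3, 4, 7, 8).

Step 4 (the proposed new reaction) is the most likely to fail. The oxetane may polymerise on the Lewis acid, carbonylation of four-membered ethers is slow, and the C3 substituent is remote from the two methylene groups the catalyst must tell apart, so the ee and even the sense of induction are unknown. A modest ee could be upgraded by crystallisation of 17 or 19. The fallback uses known chemistry and sets out from 3. Reductive cross-electrophile coupling of 3 with purchased 3-(bromomethyl)cyclobutan-1-one (NiBr2(dme), 4,4'-di-tert-butyl-2,2'-bipyridine, Zn, NaI, DMA, 60 °C) gives 3-(3,4-dimethoxybenzyl)cyclobutan-1-one F1. Desymmetrising Baeyer–Villiger oxidation of F1 (m-CPBA, Sc(OTf)3 with a chiral N,N'-dioxide ligand, EtOAc, −20 °C, or a Baeyer–Villiger monooxygenase selected for the S-lactone) then expands the four-membered ketone to the lactone, and the route is rejoined at 8.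

Step 8 is the second risk. The 3,4,5-trimethoxybenzylic alcohol ionises less readily than a 4-alkoxybenzylic one, and stronger acid or longer times let the tetrahydrofuran re-ionise and close irreversibly onto the dimethoxyphenyl ring (aryltetralin formation). Retro-aldol cleavage during the hydride reduction is a lesser risk. The fallback replaces the cationic closure by a stereospecific Williamson closure; it sets out from 17 and comes back at 19.
- Dess–Martin oxidation of the carbinol mixture gives (3R,4S)-4-(3,4-dimethoxybenzyl)-3-(3,4,5-trimethoxybenzoyl)dihydrofuran-2(3H)-one F4.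
- Chelation-controlled reduction with Zn(BH4)2 (Et2O, −20 °C) gives the single syn carbinol (3R,4S)-4-(3,4-dimethoxybenzyl)-3-[(R)-hydroxy(3,4,5-trimethoxyphenyl)methyl]dihydrofuran-2(3H)-one F5.
- LiAlH4 gives (2S,3S)-2-(3,4-dimethoxybenzyl)-3-[(R)-hydroxy(3,4,5-trimethoxyphenyl)methyl]butane-1,4-diol F6.
- TsCl (2.2 equiv) in pyridine (0 °C → 40 °C) tosylates both primary hydroxyls to the bis-tosylate F7. The benzylic hydroxyl, the only nucleophile left, then displaces the 1,4-related tosylate with retention at the benzylic carbon to give [(2R,3S,4S)-4-(3,4-dimethoxybenzyl)-2-(3,4,5-trimethoxyphenyl)tetrahydrofuran-3-yl]methyl 4-methylbenzenesulfonate F8.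
- CsOAc in DMF at 80 °C gives the acetate F9, and K2CO3 in MeOH releases 19.

Step 5 is the third risk. The high-temperature side-chain bromination can over-brominate or tar on a laboratory scale. The fallback methoxylates first and oxidises the methyl group afterwards; it sets out from 9 and comes back at 14.
- Br2 (2 equiv) in CH2Cl2 at 0 °C gives 2,6-dibromo-4-methylphenol 10, now isolated.
- NaOMe with CuCl in DMF/MeOH at 115 °C gives 2,6-dimethoxy-4-methylphenol F2.
- Aerobic oxidation of the para-methyl group through the quinone methide (O2, Co(OAc)2 cat., NaOH, MeOH, 60 °C) gives 4-hydroxy-3,5-dimethoxybenzaldehyde F3.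
- MeI and K2CO3 in acetone give 14.

Further compounds
F1 | step 4 | 3-(3,4-dimethoxybenzyl)cyclobutan-1-one | COc1ccc(CC2CC(=O)C2)cc1OC
F2 | step 5 | 2,6-dimethoxy-4-methylphenol | COc1cc(C)cc(OC)c1O
F3 | step 5 | 4-hydroxy-3,5-dimethoxybenzaldehyde (syringaldehyde) | COc1cc(C=O)cc(OC)c1O
F4 | step 8 | (3R,4S)-4-(3,4-dimethoxybenzyl)-3-(3,4,5-trimethoxybenzoyl)dihydrofuran-2(3H)-one | COc1ccc(C[C@@H]2COC(=O)[C@H]2C(=O)c2cc(OC)c(OC)c(OC)c2)cc1OC
F5 | step 8 | (3R,4S)-4-(3,4-dimethoxybenzyl)-3-[(R)-hydroxy(3,4,5-trimethoxyphenyl)methyl]dihydrofuran-2(3H)-one | COc1ccc(C[C@@H]2COC(=O)[C@H]2[C@@H](O)c2cc(OC)c(OC)c(OC)c2)cc1OC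
F6 | step 8 | (2S,3S)-2-(3,4-dimethoxybenzyl)-3-[(R)-hydroxy(3,4,5-trimethoxyphenyl)methyl]butane-1,4-diol | COc1ccc(C[C@H](CO)[C@@H](CO)[C@@H](O)c2cc(OC)c(OC)c(OC)c2)cc1OC
F7 | step 8 | (2S,3S)-2-(3,4-dimethoxybenzyl)-3-[(R)-hydroxy(3,4,5-trimethoxyphenyl)methyl]butane-1,4-diyl bis(4-methylbenzenesulfonate) | COc1ccc(C[C@H](COS(=O)(=O)c2ccc(C)cc2)[C@@H](COS(=O)(=O)c2ccc(C)cc2)[C@@H](O)c2cc(OC)c(OC)c(OC)c2)cc1OC
F8 | step 8 | [(2R,3S,4S)-4-(3,4-dimethoxybenzyl)-2-(3,4,5-trimethoxyphenyl)tetrahydrofuran-3-yl]methyl 4-methylbenzenesulfonate | COc1ccc(C[C@@H]2CO[C@@H](c3cc(OC)c(OC)c(OC)c3)[C@@H]2COS(=O)(=O)c2ccc(C)cc2)cc1OC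
F9 | step 8 | [(2R,3S,4S)-4-(3,4-dimethoxybenzyl)-2-(3,4,5-trimethoxyphenyl)tetrahydrofuran-3-yl]methyl acetate | COc1ccc(C[C@@H]2CO[C@@H](c3cc(OC)c(OC)c(OC)c3)[C@@H]2COC(C)=O)cc1OC
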